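**Retrosynthetic overview**

1. Target 24 ⇐ bis-silyl ether 23 (fluoride) ⇐ iodo alkyne 22. Ring A is closed last through the C1–C2 bond, by 6-exo-dig addition of a C2 radical to an ethynyl group on C6.
2. Feature the strategy rests on: the exocyclic methylene on C1 of ring A sits next to the spiro carbon C6, which in turn adjoins the quaternary C5. A C1 ketone there would resist olefination, whereas a C6–C≡CH unit already holds C1 and the methylene carbon.
3. 22 ⇐ aldehyde 18: C4–Br by enamine-catalysed bromination, then C2 and the C3 oxygen by anti-selective methylene transfer and iodide opening. 18 ⇐ lactol 14 by alkyne homologation.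
4. Ring B centres C6, C9, C10 ⇐ achiral spiro keto lactone 9, by chiral-base desymmetrisation, chlorination at C10 and methyl addition at C9.
5. 9 ⇐ prenyl ester 3 by Ireland–Claisen rearrangement (C5–C6 bond, both quaternary carbons). Ring order: ring B is bought, a temporary lactone ring (C1–O–C3) is made in step 3, ring A in step 15.

Key step: step 15

Atom labels: the labels of the target are used for every intermediate (ring A: C1 bearing the methylene, C2, C3, C4, C5, C6; ring B: C6 to C11), and stereodescriptors refer to these labels; in the lactone intermediates the ring oxygen joins C1 and C3.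

Assumption: the lithium amide of (R,R)-bis(1-phenylethyl)amine is taken to deprotonate the C10 arm (the sense that leads to the (S)-enol silane of 4-tert-butylcyclohexanone), and (2R,5R)-2,5-diphenylpyrrolidine to give the (4S)-bromide; if either sense proves opposite, the antipode of that reagent is used.

**Route**

Step 1
Reactants: 1 1,4-dioxaspiro[4.5]decane-8-carboxylic acid; 2 1-bromo-3-methylbut-2-ene (prenyl bromide)
Product: 3 3-methylbut-2-en-1-yl 1,4-dioxaspiro[4.5]decane-8-carboxylate
Conditions: K2CO3, DMF, 23 °C
Reagents that add atoms: none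
Why: Carboxylate O-alkylation (SN2) by the primary allylic bromide should give the prenyl ester under conditions that leave the dioxolane untouched.

Step 2
Reactants: 3 3-methylbut-2-en-1-yl 1,4-dioxaspiro[4.5]decane-8-carboxylate
Product: 6 8-(2-methylbut-3-en-2-yl)-1,4-dioxaspiro[4.5]decane-8-carboxylic acid, via silyl ketene acetal 4 (not isolated), via trimethylsilyl ester 5 (not isolated)
Conditions: LiN(i-Pr)2, THF, −78 °C; Me3SiCl, −78 to 65 °C; H2O
Reagents that add atoms: none
Why: Ireland–Claisen rearrangement, in which the silyl ketene acetal rearranges through a chair [3,3] transition state and joins C6 to the dimethyl-substituted allyl terminus, so that both quaternary carbons C5 and C6 arise in one bond-forming event; ring B is still symmetric, so no stereocentre is formed.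

Step 3
Reactants: 6 8-(2-methylbut-3-en-2-yl)-1,4-dioxaspiro[4.5]decane-8-carboxylic acid
Product: 9 5,5-dimethyl-2-oxaspiro[5.5]undecane-1,9-dione, via hydroxy acid 7 (not isolated), via ketal lactone 8 (not isolated)
Conditions: 9-borabicyclo[3.3.1]nonane (9-BBN-H, 2.5 equiv), THF, 0 to 23 °C; NaOH, H2O2, 0 °C; Na2SO3; then 2 M HCl, 45 °C
Reagents that add atoms: hydrogen peroxide, OO
Why: Hydroboration–oxidation followed by acid-mediated lactonisation and ketal hydrolysis: the borane should add to the terminus of the vinyl group on the quaternary carbon while the acid is only converted into a slowly reduced acyloxyborane, and aqueous acid then closes the gem-dialkyl-favoured six-membered lactone (C1–O–C3) and frees the C9 ketone.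

Step 4
Reactants: 9 5,5-dimethyl-2-oxaspiro[5.5]undecane-1,9-dione
Product: 10 (6R)-enol silane of 9 with the C9=C10 double bond and a trimethylsilyloxy group on C9
Conditions: LiN[(R)-CH(Me)Ph]2 (from the amine hydrochloride and n-BuLi, LiCl present), Me3SiCl (internal quench), THF, −100 to −78 °C
Reagents that add atoms: chlorotrimethylsilane, C[Si](C)(C)Cl
Why: Enantioselective deprotonation of a prochiral 4,4-disubstituted cyclohexanone by a chiral lithium amide with in situ silylation: ring B is locked with the C5 group equatorial, the base removes one of the two enantiotopic axial α-hydrogens, and the choice of the C10 arm fixes the configuration of C6.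

Step 5
Reactants: 10 (6R)-enol silane of 9
Product: 11 (6R,10S)-10-chloro-5,5-dimethyl-2-oxaspiro[5.5]undecane-1,9-dione (chlorine equatorial, trans to the axial C1 carbonyl)
Conditions: NCS, THF, −78 to 0 °C; then LiCl, DMF, 23 °C
Reagents that add atoms: N-chlorosuccinimide, O=C1CCC(=O)N1Cl
Why: Electrophilic α-chlorination of a silyl enol ether places chlorine regiospecifically on C10, and the C10 configuration is set thermodynamically because chloride exchange (SN2 at the α-keto carbon) equilibrates the epimers toward the equatorial chloride, which avoids the 1,3-diaxial contact with the axial C1 carbonyl.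

Step 6
Reactants: 11 (6R,10S)-10-chloro-5,5-dimethyl-2-oxaspiro[5.5]undecane-1,9-dione
Product: 12 (6R,9R,10S)-10-chloro-9-hydroxy-5,5,9-trimethyl-2-oxaspiro[5.5]undecan-1-one (hydroxyl axial and cis to chlorine, methyl equatorial)
Conditions: MeMgBr, Et2O–CH2Cl2, −78 °C; aq. NH4Cl
Reagents that add atoms: methylmagnesium bromide, C[Mg]Br
Why: Grignard addition to an α-chloro ketone, chemoselective for the activated ketone over the hindered lactone; with the chair locked and chlorine equatorial, methyl should enter equatorially, trans to the adjacent C–Cl bond (torsional and dipole control), which sets C9 with the hydroxyl cis to chlorine as in the classical chlorohydrin synthesis from 2-chlorocyclohexanone.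

Step 7
Reactants: 12 (6R,9R,10S)-chlorohydrin lactone
Product: 13 (6R,9R,10S)-10-chloro-5,5,9-trimethyl-9-(triethylsilyloxy)-2-oxaspiro[5.5]undecan-1-one
Conditions: Et3SiOTf, 2,6-lutidine, CH2Cl2, −78 to 0 °C
Reagents that add atoms: triethylsilyl trifluoromethanesulfonate, CC[Si](CC)(CC)OS(=O)(=O)C(F)(F)F
Why: Silyl triflate silylation of the tertiary alcohol, which masks the chlorohydrin against alkoxide-driven rearrangement in the basic steps that follow.

Step 8
Reactants: 13 triethylsilyl ether of the chlorohydrin lactone
Product: 14 (6R,9R,10S)-lactol (C1 hemiacetal, anomer mixture) of 13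
Conditions: i-Bu2AlH, CH2Cl2, −78 °C; MeOH, aq. KNaC4H4O6
Reagents that add atoms: none
Why: Partial reduction of a lactone by i-Bu2AlH, which should stop at the lactol because the tetrahedral aluminate is stable at −78 °C; the anomeric centre is of no consequence.

Step 9
Reactants: 14 (6R,9R,10S)-lactol; 15 dimethyl (1-diazo-2-oxopropyl)phosphonate
Product: 17 (6R,9R,10S)-alkynol (ring B with ethynyl and the chain C5Me2–C4H2–C3H2OH on C6), via hydroxy aldehyde 16 (not isolated)
Conditions: K2CO3, MeOH, 0 to 23 °C
Reagents that add atoms: none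
Why: Ohira–Bestmann (Seyferth–Gilbert) homologation acting on the open hydroxy aldehyde form of the lactol: the non-enolisable C1 aldehyde should be converted by way of the diazoalkene and a 1,2-hydrogen shift into the terminal alkyne, which frees the C3 hydroxyl at the same time.

Step 10
Reactants: 17 (6R,9R,10S)-alkynol
Product: 18 (6R,9R,10S)-aldehyde (chain C5Me2–C4H2–C3HO)
Conditions: Dess–Martin periodinane, NaHCO3, CH2Cl2, 0 to 23 °C
Reagents that add atoms: none
Why: Dess–Martin oxidation of the primary alcohol under buffered conditions, to which the silyl ether, the chloride and the alkyne are inert.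

Step 11
Reactants: 18 (6R,9R,10S)-aldehyde
Product: 19 (4S,6S,9R,10S)-α-bromo aldehyde (bromine on C4), used crude
Conditions: (2R,5R)-2,5-diphenylpyrrolidine (20 mol%), PhCO2H (20 mol%), 4,4-dibromo-2,6-di-tert-butylcyclohexa-2,5-dien-1-one, H2O, CH2Cl2–pentane, −40 °C
Reagents that add atoms: 4,4-dibromo-2,6-di-tert-butylcyclohexa-2,5-dien-1-one, CC(C)(C)C1=CC(Br)(Br)C=C(C(C)(C)C)C1=O
Why: Enamine-catalysed asymmetric α-bromination of an aldehyde: the twofold-symmetric pyrrolidine forms the E-enamine and shields one of its faces, so bromine should be delivered to C4 under catalyst control, independently of the remote ring B centres.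

Step 12
Reactants: 19 (4S,6S,9R,10S)-α-bromo aldehyde
Product: 20 (3R,4S,6S,9R,10S)-bromo epoxide (oxirane on C2–C3)
Conditions: Me3S+ I−, KN(SiMe3)2, THF, −10 °C; then 19 added at −78 °C
Reagents that add atoms: trimethylsulfonium iodide, C[S+](C)C.[I-]
Why: Corey–Chaykovsky epoxidation: the unstabilised ylide should add irreversibly to the aldehyde faster than it deprotonates C4–H or the alkyne, and attack anti to the C–Br dipole and away from quaternary C5 (Cornforth, polar Felkin–Anh model) sets C3 anti to C4 before the betaine closes to the terminal epoxide.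

Step 13
Reactants: 20 (3R,4S,6S,9R,10S)-bromo epoxide
Product: 21 (3S,4S,6S,9R,10S)-iodohydrin (C2H2I, C3–OH, C4–Br)
Conditions: LiI, AcOH, THF, 0 to 23 °C
Reagents that add atoms: lithium iodide, [Li+].[I-]
Why: Acid-assisted SN2 opening of a terminal epoxide by iodide at the primary carbon C2, which leaves the C3–O bond and hence the C3 configuration untouched (the descriptor changes only through priority).

Step 14
Reactants: 21 (3S,4S,6S,9R,10S)-iodohydrin
Product: 22 (3S,4S,6S,9R,10S)-iodo alkyne with C3–OSi(t-Bu)Me2 and C9–OSiEt3 (the cyclisation precursor)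
Conditions: t-BuMe2SiOTf, 2,6-lutidine, CH2Cl2, −78 to −20 °C
Reagents that add atoms: tert-butyldimethylsilyl trifluoromethanesulfonate, CC(C)(C)[Si](C)(C)OS(=O)(=O)C(F)(F)F
Why: Silyl triflate silylation of the hindered secondary alcohol with a weak base at low temperature, which should outrun closure of the iodohydrin to the epoxide.

Step 15
Reactants: 22 (3S,4S,6S,9R,10S)-iodo alkyne bis-silyl ether
Product: 23 (3R,4S,6S,9R,10S)-bis-silyl ether of the target (ring A closed, exocyclic methylene on C1)
Conditions: (Me3Si)3SiH (1.15 equiv, slow addition), Et3B (0.3 equiv), air, PhMe (0.01 M), −20 to 0 °C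
Reagents that add atoms: none
Why: Ethyl radicals from Et3B and oxygen start a chain in which the silyl radical abstracts iodine from the primary C2–I bond, the C2 radical adds to the alkyne carbon C1 bonded to C6 to form the C1–C2 bond, and the resulting σ-vinyl radical takes hydrogen from the silane to give the methylene and regenerate the silyl radical. The closest known reaction type is the silane- or stannane-mediated reductive cyclisation of hept-6-ynyl iodides. Ring A is closed in the 6-exo-dig mode. No stereocentre is created, and none of the five existing ones is a radical site, so C3, C4, C6, C9 and C10 are carried through unchanged. The step needs iodine abstraction in preference to the secondary C4–Br and C10–Cl bonds, which the much weaker primary C–I bond, the low temperature and the limited amount of silane should secure; it also needs exo addition and ring closure faster than hydrogen transfer to C2, which the two quaternary carbons C5 and C6 (folded chain, no propargylic hydrogen for 1,5-transfer) and slow addition of the silane at high dilution should secure.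

Step 16
Reactants: 23 bis-silyl ether of the target
Product: 24 target, (3R,4S,6S,9R,10S)-4-bromo-10-chloro-5,5,9-trimethyl-1-methylidenespiro[5.5]undecane-3,9-diol
Conditions: HF·pyridine, pyridine, THF, 0 to 23 °C
Reagents that add atoms: none
Why: Fluoride-mediated cleavage of both silyl ethers under buffered, non-basic conditions, which should spare the two halides and the exocyclic alkene; both halohydrins are cis and cannot close to epoxides.

**Compound list**

1 | 1,4-dioxaspiro[4.5]decane-8-carboxylic acid | OC(=O)C1CCC2(CC1)OCCO2 | starting material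
2 | 1-bromo-3-methylbut-2-ene (prenyl bromide) | CC(C)=CCBr | starting material
3 | 3-methylbut-2-en-1-yl 1,4-dioxaspiro[4.5]decane-8-carboxylate | CC(C)=CCOC(=O)C1CCC2(CC1)OCCO2 | intermediate
4 | trimethylsilyl ketene acetal of 3 | CC(C)=CCOC(O[Si](C)(C)C)=C1CCC2(CC1)OCCO2 | intermediate (not isolated)
5 | trimethylsilyl 8-(2-methylbut-3-en-2-yl)-1,4-dioxaspiro[4.5]decane-8-carboxylate | C=CC(C)(C)C1(C(=O)O[Si](C)(C)C)CCC2(CC1)OCCO2 | intermediate (not isolated)
6 | 8-(2-methylbut-3-en-2-yl)-1,4-dioxaspiro[4.5]decane-8-carboxylic acid | C=CC(C)(C)C1(C(=O)O)CCC2(CC1)OCCO2 | intermediate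
7 | 8-(4-hydroxy-2-methylbutan-2-yl)-1,4-dioxaspiro[4.5]decane-8-carboxylic acid | OCCC(C)(C)C1(C(=O)O)CCC2(CC1)OCCO2 | intermediate (not isolated)
8 | ethylene ketal of keto lactone 9 (δ-lactone of 7) | CC1(C)CCOC(=O)C12CCC3(CC2)OCCO3 | intermediate (not isolated)
9 | 5,5-dimethyl-2-oxaspiro[5.5]undecane-1,9-dione | CC1(C)CCOC(=O)C12CCC(=O)CC2 | intermediate
10 | (6R)-5,5-dimethyl-9-(trimethylsilyloxy)-2-oxaspiro[5.5]undec-9-en-1-one (C9=C10) | C[Si](C)(C)OC1=CC[C@@]2(CC1)C(=O)OCCC2(C)C | intermediate
11 | (6R,10S)-10-chloro-5,5-dimethyl-2-oxaspiro[5.5]undecane-1,9-dione | O=C1CC[C@]2(C[C@@H]1Cl)C(=O)OCCC2(C)C | intermediate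
12 | (6R,9R,10S)-10-chloro-9-hydroxy-5,5,9-trimethyl-2-oxaspiro[5.5]undecan-1-one | C[C@@]1(O)CC[C@]2(C[C@@H]1Cl)C(=O)OCCC2(C)C | intermediate
13 | (6R,9R,10S)-10-chloro-5,5,9-trimethyl-9-(triethylsilyloxy)-2-oxaspiro[5.5]undecan-1-one | C[C@@]1(O[Si](CC)(CC)CC)CC[C@]2(C[C@@H]1Cl)C(=O)OCCC2(C)C | intermediate
14 | (6R,9R,10S)-10-chloro-5,5,9-trimethyl-9-(triethylsilyloxy)-2-oxaspiro[5.5]undecan-1-ol (lactol, anomer mixture) | C[C@@]1(O[Si](CC)(CC)CC)CC[C@]2(C[C@@H]1Cl)C(O)OCCC2(C)C | intermediate
15 | dimethyl (1-diazo-2-oxopropyl)phosphonate | COP(=O)(OC)C(=[N+]=[N-])C(C)=O | starting material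
16 | (6R,9R,10S)-hydroxy aldehyde: ring B with CHO and the 4-hydroxy-2-methylbutan-2-yl chain on C6, Cl on C10, Me and OSiEt3 on C9 | O=C[C@]1(C(C)(C)CCO)CC[C@@](C)(O[Si](CC)(CC)CC)[C@@H](Cl)C1 | intermediate (not isolated)
17 | (6R,9R,10S)-alkynol: as 16 with ethynyl in place of CHO | C#C[C@]1(C(C)(C)CCO)CC[C@@](C)(O[Si](CC)(CC)CC)[C@@H](Cl)C1 | intermediate
18 | (6R,9R,10S)-aldehyde: as 17 with C3HO in place of C3H2OH | C#C[C@]1(C(C)(C)CC=O)CC[C@@](C)(O[Si](CC)(CC)CC)[C@@H](Cl)C1 | intermediate
19 | (4S,6S,9R,10S)-α-bromo aldehyde: as 18 with Br on C4 | C#C[C@]1(C(C)(C)[C@H](Br)C=O)CC[C@@](C)(O[Si](CC)(CC)CC)[C@@H](Cl)C1 | intermediate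
20 | (3R,4S,6S,9R,10S)-bromo epoxide: oxirane on C2–C3, Br on C4 | C#C[C@]1(C(C)(C)[C@H](Br)[C@@H]2OC2)CC[C@@](C)(O[Si](CC)(CC)CC)[C@@H](Cl)C1 | intermediate
21 | (3S,4S,6S,9R,10S)-iodohydrin: C2H2I, C3–OH, C4–Br | C#C[C@]1(C(C)(C)[C@H](Br)[C@@H](CI)O)CC[C@@](C)(O[Si](CC)(CC)CC)[C@@H](Cl)C1 | intermediate
22 | (3S,4S,6S,9R,10S)-iodo alkyne with C3–OSi(t-Bu)Me2 and C9–OSiEt3 (cyclisation precursor) | C#C[C@]1(C(C)(C)[C@H](Br)[C@@H](CI)O[Si](C)(C)C(C)(C)C)CC[C@@](C)(O[Si](CC)(CC)CC)[C@@H](Cl)C1 | intermediate
23 | (3R,4S,6S,9R,10S)-bis-silyl ether of the target | C=C1C[C@@H](O[Si](C)(C)C(C)(C)C)[C@@H](Br)C(C)(C)[C@]12CC[C@@](C)(O[Si](CC)(CC)CC)[C@@H](Cl)C2 | intermediate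
24 | (3R,4S,6S,9R,10S)-4-bromo-10-chloro-5,5,9-trimethyl-1-methylidenespiro[5.5]undecane-3,9-diol | C=C1C[C@@H](O)[C@@H](Br)C(C)(C)[C@]12CC[C@@](C)(O)[C@@H](Cl)C2 | target

**Step count and risks**

Total step count: 16. Longest linear sequence: 16 steps (fully linear from 1).

Steps most likely to fail:

Step 15. What may go wrong: hydrogen transfer from the silane to the C2 radical before the ring closes, or further reduction at the C4–Br bond once the iodide is used up. Fallback: starting from 22, the ring is closed with no hydrogen donor present, by iodine-atom-transfer cyclisation (Et3B, air, benzene, 23 °C). The vinyl radical then takes iodine from a second molecule of 22 and gives the exocyclic vinyl iodide F1 as an E/Z mixture. The vinyl C–I bond alone is then reduced with Pd(PPh3)4 and Bu3SnH in THF at 23 °C, which should leave the alkyl bromide and chloride alone, and the route is rejoined at 23.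

Step 4. What may go wrong: insufficient discrimination between the two enantiotopic α-methylene groups, so that C6 is set with low selectivity or in the wrong sense. Fallback: starting from 9, the chiral base and the enol silane are given up for enamine catalysis. Direct α-chlorination with NCS and a 4,5-diphenylimidazolidine catalyst (2-nitrobenzoic acid, MeCN, −25 °C) lets the catalyst and the locked chair choose the arm, as in aminocatalytic desymmetrisations of 4-substituted cyclohexanones. The same chloride equilibration follows, and the route is rejoined at 11 without any new compound.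

Step 12. What may go wrong: epimerisation at C4 by the basic ylide before it adds, or poor facial selectivity in the addition to the carbonyl group. Fallback: starting from 19, C2 is brought in as a vinyl group. CH2=CHMgBr (THF, −78 °C) should add anti to the C–Br bond to give the allylic bromohydrin F2. Silylation (t-BuMe2SiOTf, 2,6-lutidine) gives the silyl ether F3. OsO4 (catalytic) with NaIO4 and 2,6-lutidine in dioxane–water cleaves the alkene, which the alkyne should survive, to the α-silyloxy aldehyde F4. NaBH4 in MeOH gives the primary alcohol F5, and I2, PPh3 and imidazole convert it into the iodide 22, where the route is rejoined.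

**Further compounds**

F1 | step 15 | exocyclic vinyl iodide (iodomethylidene analogue of 23, E/Z mixture) | IC=C1C[C@@H](O[Si](C)(C)C(C)(C)C)[C@@H](Br)C(C)(C)[C@]12CC[C@@](C)(O[Si](CC)(CC)CC)[C@@H](Cl)C2
F0 | step 4 | none | none
F2 | step 12 | allylic bromohydrin (vinyl on C3, C3–OH, C4–Br) | C#C[C@]1(C(C)(C)[C@H](Br)[C@@H](C=C)O)CC[C@@](C)(O[Si](CC)(CC)CC)[C@@H](Cl)C1
F3 | step 12 | tert-butyldimethylsilyl ether of F2 | C#C[C@]1(C(C)(C)[C@H](Br)[C@@H](C=C)O[Si](C)(C)C(C)(C)C)CC[C@@](C)(O[Si](CC)(CC)CC)[C@@H](Cl)C1
F4 | step 12 | α-silyloxy aldehyde (C2HO) | C#C[C@]1(C(C)(C)[C@H](Br)[C@@H](C=O)O[Si](C)(C)C(C)(C)C)CC[C@@](C)(O[Si](CC)(CC)CC)[C@@H](Cl)C1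
F5 | step 12 | primary alcohol (C2H2OH) | C#C[C@]1(C(C)(C)[C@H](Br)[C@@H](CO)O[Si](C)(C)C(C)(C)C)CC[C@@](C)(O[Si](CC)(CC)CC)[C@@H](Cl)C1
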